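**Strategy.** The target is C2-symmetric about its S–S bond, and in each 3,4-dimethoxy-5-methyl-2-pyranone ring C6 is the only carbon that carries neither oxygen nor methyl. Both C6–CH2 bonds are therefore made at once. The key step is a twofold photoredox decarboxylative C–H alkylation: the bis(N-hydroxyphthalimide) ester of 11,11'-disulfanediyldiundecanoic acid loses two CO2, and each primary radical adds to C6–H of 3,4-dimethoxy-5-methyl-2H-pyran-2-one (the δ-terminus of the O1–C6=C5–C4=C3–C2=O dienoate), followed by oxidation and loss of H+. Three components are joined with the disulfide already in place. The precursors are the C6-unsubstituted pyranone (three steps) and the doubly activated disulfide diacid (two steps).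

Key step: step 6

Remark: the target has no stereocentre and no stereogenic double bond, so it is one achiral compound and the route needs no stereocontrol.

**Step 1**
Reactants: 1 methyl methoxyacetate; 2 propionyl chloride
Product: 3 methyl 2-methoxy-3-oxopentanoate (racemic)
Conditions: 1 (2.1 equiv), LiHMDS (2.1 equiv, commercial solution), THF, −78 °C; 2 (1.0 equiv), −78 → 0 °C; 1 M HCl
Reagents that add atoms: none
Why: Crossed Claisen condensation, in which the lithium enolate of 1 should be C-acylated by the acid chloride while the second equivalent of enolate removes the acidic C2–H of 3 and so prevents a second acylation; the racemic C2 centre becomes sp2 in step 2.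

**Step 2**
Reactants: 3 methyl 2-methoxy-3-oxopentanoate
Product: 5 4-hydroxy-3-methoxy-5-methyl-2H-pyran-2-one, via hydroxymethylene keto ester 4 (not isolated)
Conditions: LDA (2.2 equiv, commercial solution), THF, −78 → 0 °C; HCO2Me (1.5 equiv), −78 °C → rt; 1 M HCl; crude 4, DBU (1.2 equiv), PhMe, 80 °C; 1 M HCl
Reagents that add atoms: methyl formate, COC=O
Why: Huckin–Weiler γ-acylation of the β-keto ester dianion (Claisen formylation at C4) should give 4, whose Z-enolate oxygen then attacks the methyl ester under DBU in a 6-exo-trig enol-lactonization that ends in the 4-hydroxy-2-pyranone.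

**Step 3**
Reactants: 5 4-hydroxy-3-methoxy-5-methyl-2H-pyran-2-one
Product: 6 3,4-dimethoxy-5-methyl-2H-pyran-2-one
Conditions: Me2SO4 (1.2 equiv), K2CO3 (1.5 equiv), acetone, reflux
Reagents that add atoms: dimethyl sulfate, COS(=O)(=O)OC
Why: Williamson-type O-methylation of the vinylogous acid with K2CO3/Me2SO4 in acetone is the standard condition set that favours the 4-methoxy-2-pyranone over the isomeric 2-methoxy-4-pyranone.

**Step 4**
Reactants: 7 11-sulfanylundecanoic acid (two molecules)
Product: 8 11,11'-disulfanediyldiundecanoic acid
Conditions: 30% aq. H2O2 (0.55 equiv per thiol), NaI (1 mol %), EtOAc, rt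
Reagents that add atoms: none
Why: Iodide-catalysed oxidative coupling of thiols by H2O2 (via a transient sulfenyl iodide) should stop at the disulfide and leave the carboxylic acids untouched.

**Step 5**
Reactants: 8 11,11'-disulfanediyldiundecanoic acid
Product: 9 bis(1,3-dioxoisoindolin-2-yl) 11,11'-disulfanediyldiundecanoate
Conditions: N-hydroxyphthalimide (2.2 equiv), DIC (2.3 equiv), DMAP (10 mol %), CH2Cl2, rt
Reagents that add atoms: N-hydroxyphthalimide, O=C1c2ccccc2C(=O)N1O
Why: Steglich-type carbodiimide esterification should convert both acids into redox-active N-acyloxyphthalimides, the dialkyl disulfide being inert to DIC/DMAP.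

**Step 6**
Reactants: 9 bis(1,3-dioxoisoindolin-2-yl) 11,11'-disulfanediyldiundecanoate; 6 3,4-dimethoxy-5-methyl-2H-pyran-2-one (6 equiv, excess recovered)
Product: 11 lehualide K, via mono-alkylated phthalimidoyl ester 10 (not isolated)
Conditions: fac-Ir(ppy)3 (2 mol %), TFA (4 equiv), degassed DMA (0.05 M in 9), blue LEDs (450 nm), rt, Ar
Reagents that add atoms: none
Why: Proposed new method: excited fac-Ir(ppy)3 should transfer one electron to each N-acyloxyphthalimide group of 9, N–O cleavage and loss of CO2 give a primary alkyl radical that adds to C6 of TFA-activated 6, and the delocalized C5/C3 radical is oxidized by Ir(IV) and loses the C6 proton to restore the 2-pyranone; the second event joins the pyranone-bearing mono-adduct 10 to another molecule of 6 in the same way. The closest known reaction types are the photoredox decarboxylative (Minisci-type) C–H alkylation of heteroarenes and coumarins with N-hydroxyphthalimide esters and the Giese addition of such radicals to the O-bearing carbon of chromones. No ring is closed and no stereocentre is formed. Site selectivity is secured because C6 is the only unsubstituted ring carbon and the electrophilic δ-terminus of the O1–C6=C5–C4=C3–C2=O system, so attack elsewhere would meet a fully substituted carbon and could not rearomatize. Chemoselectivity for C6 over homolytic substitution at the S–S bond is supported by the sluggish attack of primary alkyl radicals on dialkyl disulfides, the sixfold excess of 6 and the low stationary radical concentration, while reduction of a dialkyl disulfide lies beyond the potential of the catalyst. Any thiyl exchange at sulfur is degenerate in this symmetric system, and the product has no ring C–H left for over-alkylation.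

**Compound list**
1 | methyl methoxyacetate | COCC(=O)OC | starting material
2 | propionyl chloride | CCC(=O)Cl | starting material
3 | methyl 2-methoxy-3-oxopentanoate (racemic) | CCC(=O)C(OC)C(=O)OC | intermediate
4 | methyl (Z)-5-hydroxy-2-methoxy-4-methyl-3-oxopent-4-enoate (enol form of the 5-formyl keto ester, racemic at C2, not isolated) | COC(=O)C(OC)C(=O)/C(C)=C\O | intermediate
5 | 4-hydroxy-3-methoxy-5-methyl-2H-pyran-2-one | COc1c(O)c(C)coc1=O | intermediate
6 | 3,4-dimethoxy-5-methyl-2H-pyran-2-one | COc1c(C)coc(=O)c1OC | intermediate
7 | 11-sulfanylundecanoic acid (11-mercaptoundecanoic acid) | OC(=O)CCCCCCCCCCS | starting material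
8 | 11,11'-disulfanediyldiundecanoic acid | OC(=O)CCCCCCCCCCSSCCCCCCCCCCC(=O)O | intermediate
9 | bis(1,3-dioxoisoindolin-2-yl) 11,11'-disulfanediyldiundecanoate | O=C(CCCCCCCCCCSSCCCCCCCCCCC(=O)ON1C(=O)c2ccccc2C1=O)ON1C(=O)c2ccccc2C1=O | intermediate
10 | 1,3-dioxoisoindolin-2-yl 11-{[10-(4,5-dimethoxy-3-methyl-6-oxo-6H-pyran-2-yl)decyl]disulfanyl}undecanoate (not isolated) | COc1c(C)c(CCCCCCCCCCSSCCCCCCCCCCC(=O)ON2C(=O)c3ccccc3C2=O)oc(=O)c1OC | intermediate
11 | lehualide K, 6,6'-[disulfanediylbis(decane-10,1-diyl)]bis(3,4-dimethoxy-5-methyl-2H-pyran-2-one) | COc1c(C)c(CCCCCCCCCCSSCCCCCCCCCCc2oc(=O)c(OC)c(OC)c2C)oc(=O)c1OC | target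

**Totals.** Total step count: 6. Longest linear sequence: 4 steps (steps 1, 2, 3, 6); the linker branch (steps 4, 5) joins at step 6.

**Steps most likely to fail**

1. Step 6 (proposed new method). Capture of the alkyl radical by the electron-rich pyranone may be too slow. Homolytic substitution at the S–S bond, hydrogen-atom transfer to the radical or loss of the second active ester could then take over, so that only one end couples. Fallback with known reaction types only, setting out from 6 and coming back at 11:
   - 6 is deprotonated at C6 with TMPZnCl·LiCl (THF, 25 °C) to (4,5-dimethoxy-3-methyl-6-oxo-6H-pyran-2-yl)zinc chloride F1.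
   - Quenching with I2 gives 6-iodo-3,4-dimethoxy-5-methyl-2H-pyran-2-one F2.
   - Purchased 10-bromodec-1-ene (C=CCCCCCCCCBr) is S-alkylated with triphenylmethanethiol (K2CO3, DMF) to (dec-9-en-1-yl)(trityl)sulfane F3.
   - Hydroboration of F3 with 9-BBN-H (THF) gives 9-[10-(tritylsulfanyl)decyl]-9-borabicyclo[3.3.1]nonane F4.
   - B-alkyl Suzuki–Miyaura coupling of F4 with F2 (Pd(dppf)Cl2, K3PO4, THF/DMF/H2O, 50 °C) forms the same C6–CH2 bond and gives 3,4-dimethoxy-5-methyl-6-[10-(tritylsulfanyl)decyl]-2H-pyran-2-one F5.
   - I2 in CH2Cl2/MeOH removes the trityl groups oxidatively and closes the S–S bond, giving 11.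

2. Step 2. The dianion of the α-methoxy β-keto ester may form incompletely or be formylated on oxygen, and the formyl keto ester may self-condense before ring closure. Fallback setting out from 3 and coming back at 5: 3 is heated with tert-butoxybis(dimethylamino)methane (PhMe, 80 °C), which aminomethylenates the only CH2 group next to the ketone and gives methyl (E)-5-(dimethylamino)-2-methoxy-4-methyl-3-oxopent-4-enoate F6. Warm aqueous HCl/AcOH then hydrolyses the enaminone to the hydroxymethylene ketone, which lactonizes to 5.

3. Step 3. Methylation may take place at the lactone carbonyl oxygen and lead into the 2-methoxy-4-pyranone series. Fallback setting out from 3 and coming back at 6, which fixes the methoxy group before the ring exists: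
   - 3 is converted with HC(OMe)3 and catalytic H2SO4 in MeOH into the enol ether methyl (Z)-2,3-dimethoxypent-2-enoate F7 (an E/Z mixture is expected to equilibrate under the later acid treatment).
   - γ-Deprotonation (LDA, THF, −78 °C) and vinylogous formylation with methyl formate give methyl (Z)-2,3-dimethoxy-4-methyl-5-oxopent-2-enoate F8.
   - Acid-catalysed enol lactonization (TsOH, PhMe, 80 °C) gives 6.

**Further compounds**
F1 | step 6 | (4,5-dimethoxy-3-methyl-6-oxo-6H-pyran-2-yl)zinc chloride | COc1c(C)c([Zn]Cl)oc(=O)c1OC
F2 | step 6 | 6-iodo-3,4-dimethoxy-5-methyl-2H-pyran-2-one | COc1c(C)c(I)oc(=O)c1OC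
F3 | step 6 | (dec-9-en-1-yl)(trityl)sulfane | C=CCCCCCCCCSC(c1ccccc1)(c1ccccc1)c1ccccc1
F4 | step 6 | 9-[10-(tritylsulfanyl)decyl]-9-borabicyclo[3.3.1]nonane | B1(CCCCCCCCCCSC(c2ccccc2)(c2ccccc2)c2ccccc2)C2CCCC1CCC2
F5 | step 6 | 3,4-dimethoxy-5-methyl-6-[10-(tritylsulfanyl)decyl]-2H-pyran-2-one | COc1c(C)c(CCCCCCCCCCSC(c2ccccc2)(c2ccccc2)c2ccccc2)oc(=O)c1OC
F6 | step 2 | methyl (E)-5-(dimethylamino)-2-methoxy-4-methyl-3-oxopent-4-enoate | COC(=O)C(OC)C(=O)/C(C)=C/N(C)C
F7 | step 3 | methyl (Z)-2,3-dimethoxypent-2-enoate | CC/C(OC)=C(/OC)C(=O)OC
F8 | step 3 | methyl (Z)-2,3-dimethoxy-4-methyl-5-oxopent-2-enoate | O=CC(C)/C(OC)=C(/OC)C(=O)OC
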